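The runs are simulated for an exercise, and the scatter is random.

A small charge of substrate, 0.024 M, gives nearly the same share of target at 80.0 s as a large one, 0.33 M: 6.4% against 5.5%, with a scatter of 0.5 percentage points. So two chemists freeze the substrate and argue over time.

| flask | substrate | partner | remark | time |
|---|---|---|---|---|
| west | 0.024 M | 0.11 M | run made earlier |  |
| north-west | 0.086 M | 0.11 M | run made earlier |  |
| east | 0.33 M | 0.11 M | run made earlier |  |
| south-west | 0.10 M | 0.17 M | run made earlier |  |
| theta | 0.10 M | 0.150 M |  | 2.0 min |
| alpha | 0.30 M | 0.300 M |  | 2.0 min |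
| epsilon | 0.025 M | 0.200 M |  | 2.0 min |
| zeta | 0.060 M | 0.0800 M |  | 2.0 min |
| eta | 0.10 M | 0.110 M |  | 2.0 min |
| gamma | 0.10 M | 0.400 M |  | 2.0 min |

| run | time / s | target / % |
|---|---|---|
| west | 15.0 | 0 |
| west | 30.0 | 1.0 |
| west | 50.0 | 1.9 |
| west | 60.0 | 2.8 |
| west | 80.0 | 6.4 |
| north-west | 10.0 | 0 |
| north-west | 20.0 | 0.6 |
| north-west | 40.0 | 1.7 |
| north-west | 60.0 | 2.0 |
| north-west | 80.0 | 6.3 |
| east | 15.0 | 0.6 |
| east | 30.0 | 0.1 |
| east | 50.0 | 1.6 |
| east | 60.0 | 2.7 |
| east | 80.0 | 5.5 |
| south-west | 10.0 | 0.4 |
| south-west | 12.0 | 1.0 |
| south-west | 25.0 | 0.3 |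
| south-west | 40.0 | 1.0 |
| south-west | 80.0 | 8.7 |

(each reading ± 0.5 percentage points)

- all flasks from highest to lowest amount of target, in percent of the substrate charged, at 2.0 min (theta / alpha / epsilon / zeta / eta / gamma)
- the amount of target, in percent of the substrate charged of the flask you put first, at 2.0 min
- the amount of target, in percent of the substrate charged of the flask you put last, at 2.0 min



At partner 0.11 M, the west, north-west and east runs average 2.50% at 60.0 s and 6.07% at 80.0 s, after a lag phase. The flasks are asked at 2.0 min, beyond any reading.

I say the lag is over, so I draw the last slope straight on. That gives the stretch G = 2.18: target at 2.0 min divided by target at 80.0 s, charges held. Eta then reaches 13.2%.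

The forecaster says the curve keeps bending upward: “The curves show a lag”. It takes eta from about 6% to 16%.

Both of us rank the flasks by partner charge. The south-west reading gives me an apparent order in partner, n = 0.828. So I expect gamma at 38.5% and zeta at 10.1%.

The forecast reads gamma > alpha > epsilon > theta > eta > zeta, with 45% first (range 32% to 65%) and 12% last (range 8% to 19%).

The simulation gives gamma > alpha > epsilon > theta > eta > zeta, with gamma at 33.3% and zeta at 9.43%. The order stands. The forecast lies above gamma's value by 12 points, and my figure lies above gamma's value by 5.2 points.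

    substrate → open intermediate (k = 0.00860 s⁻¹)
    partner → second intermediate (k = 0.0150 s⁻¹)
    open intermediate + second intermediate → target (k = 0.0600 L mol⁻¹ s⁻¹)
    second intermediate → side product (k = 0.00510 s⁻¹)

The charges of gamma give 17.5% at 80.0 s and 33.3% at 2.0 min, a stretch of 1.90 against G of 2.18. The south-west flask stretches by 2.07. The forecast's bending curve has its region earlier: gamma rises as time to the power 2.05 from 50 s to 80.0 s, then to the power 1.59. Gamma's 33.3% at 2.0 min comes from the time allowed together with the path from second intermediate to side product. Without that path, gamma reaches 38.7% at 2.0 min. Left ten times as long, with the path in place, gamma reaches 87.9%.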